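**Plan**
1. Retrosynthesis: the three esters and the C16 methylene are unmasked last. Ring D is cut at C8–C15, ring B at C6=C8 (aldol condensation), ring A at C4–C5, C10–C5 and C10–C1 (enolate alkylations and a Michael closure). This leaves a ring C cyclohexanone made from cyclohex-2-en-1-one.
2. Forward: ring C (enone alkylation, isopropenyl conjugate addition) → temporary cis lactone C8–O–C20 → ring A built spiro at C10 → lactone opened, ring B closed → ring D closed → methylene and acids released.
3. Enabling feature: C8 is the β-carbon of the C7 ester through C6 (C6=C8 in ring B) and C15 is an aldehyde carbon, so both are acceptor carbons. One-electron reduction turns C15 into a nucleophilic ketyl; the C13 side chain sits 1,3 to C8 on ring C, so closure is 5-exo and gives the bicyclo[3.2.1]octane.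
4. Stereochemistry: C13 from the [Rh(cod)2]BF4/(R)-BINAP conjugate addition; C9 by equilibration (trans to C13); C10 by two convex-face substitutions on the lactone; C4 and C5 in a chair Michael closure; C8 and C15 in the ketyl step, relayed from C13; C6 by equilibration.
5. Helpers: the lactone (rigid template for C10), a phenylsulfanyl group on C17 (keeps C16 saturated during the radical step) and three methyl esters; all are removed.

Key step: step 12

Assumption: atom labels C1–C20 and rings A–D follow gibberellane numbering for all intermediates; methyl (2E)-3-iodoprop-2-enoate and potassium trifluoro(prop-1-en-2-yl)borate are taken as purchasable.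

**Step 1**
Reactants: 1 cyclohex-2-en-1-one; 2 methyl bromoacetate
Product: 3 methyl 2-(2-oxocyclohex-3-en-1-yl)acetate (racemic)
Conditions: LiN(i-Pr)2, THF, −78 °C; then 2, −78 → −20 °C
Reagents that add atoms: none
Why: kinetic deprotonation of the enone at the saturated α' carbon (future C9) followed by SN2 enolate alkylation joins C9 to C10; the new centre is racemic and is corrected in step 2.

**Step 2**
Reactants: 3 methyl 2-(2-oxocyclohex-3-en-1-yl)acetate; 4 potassium trifluoro(prop-1-en-2-yl)borate
Product: 6 methyl 2-[(1S,4R)-2-oxo-4-(prop-1-en-2-yl)cyclohexyl]acetate, via cis keto ester 5 (not isolated)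
Conditions: [Rh(cod)2]BF4 (3 mol %), (R)-BINAP (3.3 mol %), toluene/H2O, 100 °C; then DBU (0.2 equiv), rt
Reagents that add atoms: none
Why: the Hayashi–Miyaura asymmetric conjugate addition under [Rh(cod)2]BF4/(R)-BINAP catalysis should set C13 (R) under ligand control on both enantiomers of 3 ((R)-BINAP being the antipode of the ligand that gives (S)-3-substituted cyclohexanones), and base equilibration of the ketone α-centre C9 should converge on the trans diequatorial isomer.

**Step 3**
Reactants: 6 methyl 2-[(1S,4R)-2-oxo-4-(prop-1-en-2-yl)cyclohexyl]acetate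
Product: 8 (3aS,6R,7aS)-6-(prop-1-en-2-yl)hexahydro-1-benzofuran-2(3H)-one, via hydroxy ester 7 (not isolated)
Conditions: LiBH(s-Bu)3 (L-Selectride), THF, −78 °C → rt; then 1 M HCl
Reagents that add atoms: none
Why: the bulky hydride should attack the ketone from the equatorial direction to give the axial C8 alcohol cis to the C9 side chain, which lactonises by acyl substitution to the cis-fused γ-lactone that serves as the template for C10.

**Step 4**
Reactants: 8 (3aS,6R,7aS)-6-(prop-1-en-2-yl)hexahydro-1-benzofuran-2(3H)-one; 9 1,3-dibromopropane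
Product: 10 (3S,3aS,6R,7aS)-3-(3-bromopropyl)-6-(prop-1-en-2-yl)hexahydro-1-benzofuran-2(3H)-one
Conditions: LiN(i-Pr)2, THF, −78 °C; 9 (5 equiv), DMPU, −78 → −30 °C
Reagents that add atoms: none
Why: SN2 alkylation of the lactone enolate installs C1–C3; the electrophile should enter anti to the ring-fusion C9–C11 bond (convex face), although this C10 centre is enolised again in step 5.

**Step 5**
Reactants: 10 (3S,3aS,6R,7aS)-3-(3-bromopropyl)-6-(prop-1-en-2-yl)hexahydro-1-benzofuran-2(3H)-one; 11 methyl (2E)-3-iodoprop-2-enoate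
Product: 12 methyl (2E)-3-[(3S,3aS,6R,7aS)-3-(3-bromopropyl)-2-oxo-6-(prop-1-en-2-yl)octahydro-1-benzofuran-3-yl]prop-2-enoate
Conditions: LiN(i-Pr)2, THF, −78 °C; 11, −78 → −40 °C
Reagents that add atoms: none
Why: conjugate addition–elimination (vinylic substitution) of the tertiary lactone enolate on the β-iodoacrylate should keep the E geometry, and the second substituent again enters on the convex face, which fixes quaternary C10 with C5 anti to C11 and the C1 chain syn to it.

**Step 6**
Reactants: 12 methyl (2E)-3-[(3S,3aS,6R,7aS)-3-(3-bromopropyl)-2-oxo-6-(prop-1-en-2-yl)octahydro-1-benzofuran-3-yl]prop-2-enoate; 13 methyl propanoate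
Product: 15 methyl (3S,2'R,3'R,3aS,6R,7aS)-2'-(2-methoxy-2-oxoethyl)-3'-methyl-2-oxo-6-(prop-1-en-2-yl)octahydrospiro[1-benzofuran-3,1'-cyclohexane]-3'-carboxylate, via alkylated diester 14 (not isolated)
Conditions: LiN(i-Pr)2, 13, THF–DMPU, −78 → −20 °C; then LiN(i-Pr)2 (1.3 equiv), −78 → −20 °C; H2O
Reagents that add atoms: none
Why: ester enolate alkylation of the bromide followed by a 6-exo-trig intramolecular Michael addition of the C4 enolate to C5 closes ring A; a chair transition state with the bulky C9 and the (E)-acrylate arm equatorial should set C5, and lithium bridging between the enolate oxygen and the axial lactone carbonyl should place C19 axial (cis to C20) at C4.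

**Step 7**
Reactants: 15 spiro lactone diester
Product: 17 dimethyl (1S,2R,3R)-1-[(1S,2S,4R)-2-hydroxy-4-(prop-1-en-2-yl)cyclohexyl]-2-(2-methoxy-2-oxoethyl)-3-methylcyclohexane-1,3-dicarboxylate, via dipotassium salt 16 (not isolated)
Conditions: KOH (3 equiv), MeOH/H2O, 65 °C; CO2 to pH 9, evaporate; MeI (3 equiv), DMF, rt
Reagents that add atoms: potassium hydroxide, [K+].[OH-]; iodomethane, CI
Why: saponification opens the hindered γ-lactone (and the C7 ester), and SN2 O-methylation of the carboxylate salts traps the open form as the triester before it can relactonise; no stereocentre is touched.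

**Step 8**
Reactants: 17 hydroxy triester
Product: 18 dimethyl (1S,2R,3R)-2-(2-methoxy-2-oxoethyl)-3-methyl-1-[(1S,4R)-2-oxo-4-(prop-1-en-2-yl)cyclohexyl]cyclohexane-1,3-dicarboxylate
Conditions: Dess–Martin periodinane, CH2Cl2, 0 °C → rt
Reagents that add atoms: none
Why: Dess–Martin oxidation of the secondary C8 alcohol is neutral and leaves the isopropenyl group, the esters and the equatorial C9 centre alone.

**Step 9**
Reactants: 18 keto triester
Product: 20 trimethyl (1R,4aR,4bR,7R,9aR)-1-methyl-7-(prop-1-en-2-yl)-2,3,4,4a,4b,5,6,7,8,9a-decahydro-1H-fluorene-1,4a,9-tricarboxylate (rings A, B and C with C6=C8), via aldol adduct 19 (not isolated)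
Conditions: NaOMe (0.5 equiv), MeOH, 65 °C
Reagents that add atoms: none
Why: intramolecular aldol condensation (5-exo attack of the C6 ester enolate on the C8 ketone, then E1cB dehydration) closes ring B between the two equatorial arms of ring A and so gives the trans A/B fusion, while the epimerisable C9 should settle in the form that keeps the isopropenyl group equatorial on ring C.

**Step 10**
Reactants: 20 tricyclic enoate
Product: 21 trimethyl (1R,4aR,4bR,7R,9aR)-1-methyl-7-(3-oxoprop-1-en-2-yl)-2,3,4,4a,4b,5,6,7,8,9a-decahydro-1H-fluorene-1,4a,9-tricarboxylate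
Conditions: SeO2 (1.1 equiv), 1,4-dioxane, 80 °C
Reagents that add atoms: selenium dioxide, O=[Se]=O
Why: Riley allylic oxidation (ene reaction, then [2,3]-shift) should act on the only electron-rich alkene and turn the isopropenyl methyl group (C15) into the aldehyde; the tetrasubstituted enoate is deactivated.

**Step 11**
Reactants: 21 enal
Product: 22 trimethyl (1R,4aR,4bR,7R,9aR)-1-methyl-7-[1-oxo-3-(phenylsulfanyl)propan-2-yl]-2,3,4,4a,4b,5,6,7,8,9a-decahydro-1H-fluorene-1,4a,9-tricarboxylate (both C16 epimers)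
Conditions: PhSH (1.1 equiv), Et3N (5 mol %), CH2Cl2, 0 °C
Reagents that add atoms: benzenethiol, Sc1ccccc1
Why: thia-Michael addition to the α-methylene aldehyde makes C16 sp3 (its configuration is irrelevant because the centre is planarised again in step 13), so the ketyl of step 12 is not an allyl radical; the hindered enoate does not react.

**Step 12**
Reactants: 22 β-(phenylsulfanyl) aldehyde
Product: 25 trimethyl 15-hydroxy-17-(phenylsulfanyl)-ent-gibberellane-7,19,20-trioate (15-hydroxyl turned toward C9; both C16 epimers), via samarium enolate 23 (not isolated), via C6 epimer 24 (not isolated)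
Conditions: SmI2 (2.5 equiv), HMPA (8 equiv), t-BuOH (2.2 equiv), THF, −78 → 0 °C; then NaOMe (0.3 equiv), MeOH, rt
Reagents that add atoms: none
Why: Single-electron reduction of the aldehyde by SmI2 gives the C15 ketyl, which adds to C8, the β-carbon of the ring-B enoate (C6=C8–C7), and a second electron turns the C6 radical into a samarium ester enolate that t-BuOH protonates; the closest known reaction type is the samarium diiodide ketyl–olefin (ketyl–enoate) reductive cyclisation. Ring D (C8–C14–C13–C16–C15) closes in the 5-exo-trig mode through a boat-like ring C, which converts the six-membered ring into the bicyclo[3.2.1]octane. C8 is controlled by C13, because the two-atom tether reaches only the face of C8 syn to the side chain; C15 is controlled by the usual anti arrangement of the bulky samarium-bound oxygen and the enoate (oxygen turned away from C6, toward C9); C6 is set by enolate protonation and then by methoxide equilibration to the more stable epimer with the ester trans to C4. The step needs chemoselective reduction of the aldehyde beside three esters and a sulfide, and attack at C8 and not at C6: the aldehyde is by far the most easily reduced group, and β-attack on the enoate is both 5-exo and polarity-matched for the nucleophilic ketyl. The sulfide on C17 keeps C16 saturated, so closure cannot take place through C17 as it could from a conjugated enal radical anion.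

**Step 13**
Reactants: 25 cyclised sulfide
Product: 27 trimethyl 15-hydroxy-ent-gibberell-16-ene-7,19,20-trioate (trimethyl ester of the target), via sulfoxide 26 (not isolated)
Conditions: mCPBA (1.0 equiv), CH2Cl2, −78 °C; then CaCO3, toluene, 110 °C
Reagents that add atoms: none
Why: sulfide oxidation followed by thermal syn-elimination of the sulfoxide should give the exocyclic C16=C17 alkene regiospecifically, since the only β-hydrogen is on C16 and both C16 epimers converge.

**Step 14**
Reactants: 27 trimethyl ester of the target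
Product: 28 15-hydroxy-ent-gibberell-16-ene-7,19,20-trioic acid (the target gibberellin)
Conditions: NaSPr (12 equiv), HMPA, 60 °C; then 1 M HCl
Reagents that add atoms: none
Why: SN2 demethylation by thiolate attacks the O-methyl carbons, so the neopentyl C19 and C20 esters are cleaved without acyl substitution and the stereocentres, the allylic alcohol and the methylene group are left alone.

**Compound list**
1 | cyclohex-2-en-1-one | O=C1C=CCCC1 | starting material
2 | methyl bromoacetate | COC(=O)CBr | starting material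
3 | methyl 2-(2-oxocyclohex-3-en-1-yl)acetate (racemic) | COC(=O)CC1CCC=CC1=O | intermediate
4 | potassium trifluoro(prop-1-en-2-yl)borate | CC(=C)[B-](F)(F)F.[K+] | starting material
5 | methyl 2-[(1R,4R)-2-oxo-4-(prop-1-en-2-yl)cyclohexyl]acetate (cis keto ester) | CC(=C)[C@@H]1CC[C@H](CC(=O)OC)C(=O)C1 | intermediate
6 | methyl 2-[(1S,4R)-2-oxo-4-(prop-1-en-2-yl)cyclohexyl]acetate (trans keto ester) | CC(=C)[C@@H]1CC[C@@H](CC(=O)OC)C(=O)C1 | intermediate
7 | methyl 2-[(1S,2S,4R)-2-hydroxy-4-(prop-1-en-2-yl)cyclohexyl]acetate (formed as its lithium alkoxide) | CC(=C)[C@@H]1CC[C@@H](CC(=O)OC)[C@@H](O)C1 | intermediate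
8 | (3aS,6R,7aS)-6-(prop-1-en-2-yl)hexahydro-1-benzofuran-2(3H)-one | CC(=C)[C@@H]1CC[C@H]2CC(=O)O[C@H]2C1 | intermediate
9 | 1,3-dibromopropane | BrCCCBr | starting material
10 | (3S,3aS,6R,7aS)-3-(3-bromopropyl)-6-(prop-1-en-2-yl)hexahydro-1-benzofuran-2(3H)-one | CC(=C)[C@@H]1CC[C@H]2[C@H](CCCBr)C(=O)O[C@H]2C1 | intermediate
11 | methyl (2E)-3-iodoprop-2-enoate | COC(=O)/C=C/I | starting material
12 | methyl (2E)-3-[(3S,3aS,6R,7aS)-3-(3-bromopropyl)-2-oxo-6-(prop-1-en-2-yl)octahydro-1-benzofuran-3-yl]prop-2-enoate | CC(=C)[C@@H]1CC[C@H]2[C@](CCCBr)(/C=C/C(=O)OC)C(=O)O[C@H]2C1 | intermediate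
13 | methyl propanoate | CCC(=O)OC | starting material
14 | methyl (2E)-3-[(3S,3aS,6R,7aS)-3-(5-methoxy-4-methyl-5-oxopentyl)-2-oxo-6-(prop-1-en-2-yl)octahydro-1-benzofuran-3-yl]prop-2-enoate (both C4 epimers) | CC(=C)[C@@H]1CC[C@H]2[C@](CCCC(C)C(=O)OC)(/C=C/C(=O)OC)C(=O)O[C@H]2C1 | intermediate
15 | methyl (3S,2'R,3'R,3aS,6R,7aS)-2'-(2-methoxy-2-oxoethyl)-3'-methyl-2-oxo-6-(prop-1-en-2-yl)octahydrospiro[1-benzofuran-3,1'-cyclohexane]-3'-carboxylate (ring A spiro at C10 on the C8–O–C20 lactone) | CC(=C)[C@@H]1CC[C@H]2[C@@]3(CCC[C@@](C)(C(=O)OC)[C@H]3CC(=O)OC)C(=O)O[C@H]2C1 | intermediate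
16 | dipotassium salt of the ring-opened hydroxy diacid (C7 and C20 carboxylates, C19 methyl ester, C8 hydroxyl) | CC(=C)[C@@H]1CC[C@@H]([C@]2(C(=O)[O-])CCC[C@@](C)(C(=O)OC)[C@H]2CC(=O)[O-])[C@@H](O)C1.[K+].[K+] | intermediate
17 | dimethyl (1S,2R,3R)-1-[(1S,2S,4R)-2-hydroxy-4-(prop-1-en-2-yl)cyclohexyl]-2-(2-methoxy-2-oxoethyl)-3-methylcyclohexane-1,3-dicarboxylate | CC(=C)[C@@H]1CC[C@@H]([C@]2(C(=O)OC)CCC[C@@](C)(C(=O)OC)[C@H]2CC(=O)OC)[C@@H](O)C1 | intermediate
18 | dimethyl (1S,2R,3R)-2-(2-methoxy-2-oxoethyl)-3-methyl-1-[(1S,4R)-2-oxo-4-(prop-1-en-2-yl)cyclohexyl]cyclohexane-1,3-dicarboxylate | CC(=C)[C@@H]1CC[C@@H]([C@]2(C(=O)OC)CCC[C@@](C)(C(=O)OC)[C@H]2CC(=O)OC)C(=O)C1 | intermediate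
19 | ring-B aldol adduct (C8 tertiary alcohol, C6 methoxycarbonyl; C6 and C8 unassigned) | CC(=C)[C@@H]1CC[C@H]2[C@]3(C(=O)OC)CCC[C@@](C)(C(=O)OC)[C@H]3C(C(=O)OC)C2(O)C1 | intermediate
20 | trimethyl (1R,4aR,4bR,7R,9aR)-1-methyl-7-(prop-1-en-2-yl)-2,3,4,4a,4b,5,6,7,8,9a-decahydro-1H-fluorene-1,4a,9-tricarboxylate | CC(=C)[C@@H]1CC[C@H]2[C@]3(C(=O)OC)CCC[C@@](C)(C(=O)OC)[C@H]3C(C(=O)OC)=C2C1 | intermediate
21 | trimethyl (1R,4aR,4bR,7R,9aR)-1-methyl-7-(3-oxoprop-1-en-2-yl)-2,3,4,4a,4b,5,6,7,8,9a-decahydro-1H-fluorene-1,4a,9-tricarboxylate | C=C(C=O)[C@@H]1CC[C@H]2[C@]3(C(=O)OC)CCC[C@@](C)(C(=O)OC)[C@H]3C(C(=O)OC)=C2C1 | intermediate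
22 | trimethyl (1R,4aR,4bR,7R,9aR)-1-methyl-7-[1-oxo-3-(phenylsulfanyl)propan-2-yl]-2,3,4,4a,4b,5,6,7,8,9a-decahydro-1H-fluorene-1,4a,9-tricarboxylate (both C16 epimers) | O=CC(CSc1ccccc1)[C@@H]1CC[C@H]2[C@]3(C(=O)OC)CCC[C@@](C)(C(=O)OC)[C@H]3C(C(=O)OC)=C2C1 | intermediate
23 | cyclised bis-samarium species (C15 samarium alkoxide, C6/C7 samarium ester enolate; trivalent samarium) | c1ccccc1SCC1[C@@H]2CC[C@H]3[C@]4(C(=O)OC)CCC[C@@](C)(C(=O)OC)[C@H]4C(=C(OC)O[Sm](I)I)[C@]3(C2)[C@@H]1O[Sm](I)I | intermediate
24 | C6 epimer of 25 (C7 ester cis to C4; kinetic protonation product) | c1ccccc1SCC1[C@@H]2CC[C@H]3[C@]4(C(=O)OC)CCC[C@@](C)(C(=O)OC)[C@H]4[C@@H](C(=O)OC)[C@]3(C2)[C@@H]1O | intermediate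
25 | trimethyl 15-hydroxy-17-(phenylsulfanyl)-ent-gibberellane-7,19,20-trioate (15-hydroxyl turned toward C9; both C16 epimers) | c1ccccc1SCC1[C@@H]2CC[C@H]3[C@]4(C(=O)OC)CCC[C@@](C)(C(=O)OC)[C@H]4[C@H](C(=O)OC)[C@]3(C2)[C@@H]1O | intermediate
26 | sulfoxide of 25 (mixture at sulfur and C16) | O=S(c1ccccc1)CC1[C@@H]2CC[C@H]3[C@]4(C(=O)OC)CCC[C@@](C)(C(=O)OC)[C@H]4[C@H](C(=O)OC)[C@]3(C2)[C@@H]1O | intermediate
27 | trimethyl 15-hydroxy-ent-gibberell-16-ene-7,19,20-trioate (trimethyl ester of the target; C7, C19 and C20 methyl esters, 15-hydroxyl turned toward C9) | C=C1[C@@H]2CC[C@H]3[C@]4(C(=O)OC)CCC[C@@](C)(C(=O)OC)[C@H]4[C@H](C(=O)OC)[C@]3(C2)[C@@H]1O | intermediate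
28 | 15-hydroxy-ent-gibberell-16-ene-7,19,20-trioic acid (the target gibberellin; 15-hydroxyl turned toward C9, away from C6) | C=C1[C@@H]2CC[C@H]3[C@]4(C(=O)O)CCC[C@@](C)(C(=O)O)[C@H]4[C@H](C(=O)O)[C@]3(C2)[C@@H]1O | target

**Summary**
Total step count: 14. Longest linear sequence: 14 steps (from cyclohex-2-en-1-one).

**Steps most likely to fail**

Step 12. The ketyl may be over-reduced or may dimerise before it attacks the hindered tetrasubstituted enoate through the boat-like ring C, or the facial control at C15 may be poor. The fallback forms the same bond by polar chemistry. It sets out from 20: ozonolysis of the isopropenyl group (O3, CH2Cl2/MeOH, −78 °C; Me2S) would give the C13 acetyl compound F1. LiN(SiMe3)2 (THF, −78 → 0 °C) and then NaOMe/MeOH would close ring D by intramolecular Michael addition of the methyl-side enolate (C15) to C8 and give the 16-oxo-17-nor triester F2. Wittig methylenation (Ph3P=CH2, THF) would give the 15-deoxy 16-ene triester F3. SeO2/t-BuOOH allylic hydroxylation would be expected to give the 15-epimeric alcohol F4, Dess–Martin oxidation the 16-en-15-one F5, and Luche reduction (NaBH4, CeCl3·7H2O, MeOH, −78 °C) would invert C15 and come back to the route at 27.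

Step 6. Control of the quaternary C4 centre in the Michael closure (ester or methyl in the axial site) may be poor, or the C4 enolate may attack the lactone carbonyl. The fallback uses a much smaller anion-stabilising group. It sets out from 12: alkylation with lithiated propanenitrile (LiN(i-Pr)2, EtCN, THF–DMPU) would give the nitrile F6. A second equivalent of base would bring about the nitrile-anion Michael cyclisation, in which the small cyano group should take the axial site, and give the spiro nitrile F7. Hydration with the platinum catalyst [PtH(PMe2OH)(PMe2O)2H] (EtOH/H2O, 80 °C) would give the primary amide F8, and DMF dimethyl acetal in MeOH (60 °C) would convert the amide into the methyl ester and come back to the route at 15.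

Step 5. The hindered tertiary lactone enolate may fail to substitute the iodoacrylate (proton transfer, O-attack or closure onto the bromide). The fallback builds the acrylate arm from a one-carbon electrophile. It sets out from 10: LiN(i-Pr)2 and then gaseous formaldehyde at −78 °C, quenched with acetic acid at that temperature so that the alkoxide cannot displace the bromide, would give the hydroxymethyl lactone F9 (again from the convex face), Dess–Martin oxidation the aldehyde F10, and Wittig olefination with Ph3P=CHCO2Me (toluene, 80 °C) would come back to the route at 12.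

**Further compounds**
F1 | step 12 | trimethyl (1R,4aR,4bR,7R,9aR)-7-acetyl-1-methyl-2,3,4,4a,4b,5,6,7,8,9a-decahydro-1H-fluorene-1,4a,9-tricarboxylate | CC(=O)[C@@H]1CC[C@H]2[C@]3(C(=O)OC)CCC[C@@](C)(C(=O)OC)[C@H]3C(C(=O)OC)=C2C1
F2 | step 12 | trimethyl 16-oxo-17-nor-ent-gibberellane-7,19,20-trioate | O=C1[C@@H]2CC[C@H]3[C@]4(C(=O)OC)CCC[C@@](C)(C(=O)OC)[C@H]4[C@H](C(=O)OC)[C@]3(C2)C1
F3 | step 12 | trimethyl ent-gibberell-16-ene-7,19,20-trioate (15-deoxy analogue of 27) | C=C1[C@@H]2CC[C@H]3[C@]4(C(=O)OC)CCC[C@@](C)(C(=O)OC)[C@H]4[C@H](C(=O)OC)[C@]3(C2)C1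
F4 | step 12 | 15-epimer of 27 (15-hydroxyl turned toward C6) | C=C1[C@@H]2CC[C@H]3[C@]4(C(=O)OC)CCC[C@@](C)(C(=O)OC)[C@H]4[C@H](C(=O)OC)[C@]3(C2)[C@H]1O
F5 | step 12 | trimethyl 15-oxo-ent-gibberell-16-ene-7,19,20-trioate (16-en-15-one) | C=C1[C@@H]2CC[C@H]3[C@]4(C(=O)OC)CCC[C@@](C)(C(=O)OC)[C@H]4[C@H](C(=O)OC)[C@]3(C2)C1=O
F6 | step 6 | methyl (2E)-3-[(3S,3aS,6R,7aS)-3-(4-cyanopentyl)-2-oxo-6-(prop-1-en-2-yl)octahydro-1-benzofuran-3-yl]prop-2-enoate | CC(=C)[C@@H]1CC[C@H]2[C@](CCCC(C)C#N)(/C=C/C(=O)OC)C(=O)O[C@H]2C1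
F7 | step 6 | spiro lactone as 15 with an axial cyano group at C4 in place of the C19 ester | CC(=C)[C@@H]1CC[C@H]2[C@@]3(CCC[C@@](C)(C#N)[C@H]3CC(=O)OC)C(=O)O[C@H]2C1
F8 | step 6 | spiro lactone as 15 with a primary carboxamide at C4 in place of the C19 ester | CC(=C)[C@@H]1CC[C@H]2[C@@]3(CCC[C@@](C)(C(N)=O)[C@H]3CC(=O)OC)C(=O)O[C@H]2C1
F9 | step 5 | (3R,3aS,6R,7aS)-3-(3-bromopropyl)-3-(hydroxymethyl)-6-(prop-1-en-2-yl)hexahydro-1-benzofuran-2(3H)-one | CC(=C)[C@@H]1CC[C@H]2[C@](CCCBr)(CO)C(=O)O[C@H]2C1
F10 | step 5 | (3R,3aS,6R,7aS)-3-(3-bromopropyl)-2-oxo-6-(prop-1-en-2-yl)octahydro-1-benzofuran-3-carbaldehyde | CC(=C)[C@@H]1CC[C@H]2[C@](CCCBr)(C=O)C(=O)O[C@H]2C1
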